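**Strategy.** Flavanone locants are used; unprimed atoms belong to the 4-methoxyphenyl unit, primed atoms to the other. Everything rests on the 1,4-diketone C4(=O)–C3–C3'–C4'(=O) shared by pyranone rings C and C': both acyl carbons are joined with reversed polarity to an alkyne C3≡C3'. The precursor is a 1,4-diarylbut-2-yne-1,4-diol bis(aryl ether) with stereodefined C2 and C2', one arene carrying a formyl group and the other a vinyl mask. The key step, a carbene-catalysed intramolecular hydroacylation, joins aldehyde carbon C4 to alkyne carbon C3, closes ring C and leaves the (E)-enone C3=C3'; a later intramolecular Stetter reaction closes ring C' and sets C3 and C3'.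

Key step: step 7

Remark: ligand enantiomers are specified by the configuration they must deliver; CIP descriptors of intermediates change with substituent priorities, while the spatial arrangement at C2 and C2' is carried through unchanged.

**Step 1**
Reactants: 1 2,4,6-trihydroxybenzaldehyde; 2 benzyl bromide
Product: 3 2,4-bis(benzyloxy)-6-hydroxybenzaldehyde
Conditions: BnBr (2.05 equiv), K2CO3 (2.2 equiv), DMF, 0 °C to rt
Reagents that add atoms: benzyl bromide, BrCc1ccccc1
Why: Williamson etherification, in which the hydroxyl that stays hydrogen-bonded to the formyl group is the least nucleophilic, so two equivalents of benzyl bromide should alkylate the para and one ortho hydroxyl and leave the chelated one free.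

**Step 2**
Reactants: 4 4-(benzyloxy)benzaldehyde; 5 ethynylmagnesium bromide; 6 acetic anhydride
Product: 8 rac-1-[4-(benzyloxy)phenyl]prop-2-yn-1-yl acetate, via bromomagnesium alkoxide 7 (not isolated)
Conditions: HC≡CMgBr (1.2 equiv), THF, 0 °C; then Ac2O (1.5 equiv), 0 °C to rt
Reagents that add atoms: ethynylmagnesium bromide, C#C[Mg]Br; acetic anhydride, CC(=O)OC(C)=O
Why: Grignard addition to the aldehyde and in-flask O-acetylation of the alkoxide give the racemic propargylic ester, whose configuration is irrelevant because the next step is enantioconvergent.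

**Step 3**
Reactants: 8 rac-1-[4-(benzyloxy)phenyl]prop-2-yn-1-yl acetate; 3 2,4-bis(benzyloxy)-6-hydroxybenzaldehyde
Product: 9 2,4-bis(benzyloxy)-6-{[(1R)-1-[4-(benzyloxy)phenyl]prop-2-yn-1-yl]oxy}benzaldehyde
Conditions: (CuOTf)2·C6H6 (5 mol %), 2,6-bis(4-phenyl-4,5-dihydrooxazol-2-yl)pyridine (10 mol %, the enantiomer that gives the (R)-ether), i-Pr2NEt (1.2 equiv), CF3CH2OH, −20 °C
Reagents that add atoms: 2,4-bis(benzyloxy)-6-hydroxybenzaldehyde (3), O=Cc1c(O)cc(OCc2ccccc2)cc1OCc1ccccc1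
Why: Copper-catalysed enantioselective propargylic etherification, in which both enantiomers of 8 ionize to the same copper allenylidene and the phenoxide of the acidic, formyl-deactivated phenol 3 attacks its γ-carbon at oxygen inside the chiral pybox pocket, which sets the (R) centre that becomes C2'.

**Step 4**
Reactants: 9 2,4-bis(benzyloxy)-6-{[(1R)-1-[4-(benzyloxy)phenyl]prop-2-yn-1-yl]oxy}benzaldehyde; 10 methyltriphenylphosphonium bromide
Product: 11 1,5-bis(benzyloxy)-3-{[(1R)-1-[4-(benzyloxy)phenyl]prop-2-yn-1-yl]oxy}-2-ethenylbenzene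
Conditions: Ph3PCH3Br (1.5 equiv), KOt-Bu (1.4 equiv), THF, 0 °C to rt
Reagents that add atoms: methyltriphenylphosphonium bromide, C[P+](c1ccccc1)(c1ccccc1)c1ccccc1.[Br-]
Why: Wittig methylenation masks this formyl group as a styrene that is inert to organozinc, Mitsunobu and carbene conditions, and the ylide is too weak a base to touch the alkyne C–H or the stereocentre.

**Step 5**
Reactants: 11 1,5-bis(benzyloxy)-3-{[(1R)-1-[4-(benzyloxy)phenyl]prop-2-yn-1-yl]oxy}-2-ethenylbenzene; 12 4-methoxybenzaldehyde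
Product: 14 (1S,4S)-4-[3,5-bis(benzyloxy)-2-ethenylphenoxy]-4-[4-(benzyloxy)phenyl]-1-(4-methoxyphenyl)but-2-yn-1-ol, via methylzinc acetylide 13 (not isolated)
Conditions: Me2Zn (3 equiv), 2,6-bis{[2-(hydroxydiphenylmethyl)pyrrolidin-1-yl]methyl}-4-methylphenol (ProPhenol, 20 mol %, the enantiomer that gives Re-face addition), Ph3PO (40 mol %), toluene, 0 °C; then 12 (2 equiv), 4 °C; aq NH4Cl
Reagents that add atoms: 4-methoxybenzaldehyde (12), COc1ccc(C=O)cc1
Why: Catalytic asymmetric alkynylation, in which the dinuclear zinc–ProPhenol complex delivers the zinc alkynylide to the Re face of 12 and so sets the (1S) carbinol under catalyst control, the remote C4 centre across the alkyne having no influence.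

**Step 6**
Reactants: 14 (1S,4S)-4-[3,5-bis(benzyloxy)-2-ethenylphenoxy]-4-[4-(benzyloxy)phenyl]-1-(4-methoxyphenyl)but-2-yn-1-ol; 3 2,4-bis(benzyloxy)-6-hydroxybenzaldehyde
Product: 15 2,4-bis(benzyloxy)-6-{[(1R,4S)-4-[3,5-bis(benzyloxy)-2-ethenylphenoxy]-4-[4-(benzyloxy)phenyl]-1-(4-methoxyphenyl)but-2-yn-1-yl]oxy}benzaldehyde
Conditions: PPh3 (1.5 equiv), DIAD (1.5 equiv), toluene, −20 °C to 0 °C
Reagents that add atoms: 2,4-bis(benzyloxy)-6-hydroxybenzaldehyde (3), O=Cc1c(O)cc(OCc2ccccc2)cc1OCc1ccccc1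
Why: Mitsunobu etherification with the acidic chelated phenol 3 proceeds by SN2 displacement of the oxyphosphonium group with inversion, turning the (1S) carbinol into the (1R) aryl ether that becomes C2, while low temperature and a non-polar solvent hold back ionization of the p-methoxybenzylic centre.

**Step 7**
Reactants: 15 2,4-bis(benzyloxy)-6-{[(1R,4S)-4-[3,5-bis(benzyloxy)-2-ethenylphenoxy]-4-[4-(benzyloxy)phenyl]-1-(4-methoxyphenyl)but-2-yn-1-yl]oxy}benzaldehyde
Product: 16 (2R,3E)-5,7-bis(benzyloxy)-3-{(2R)-2-[3,5-bis(benzyloxy)-2-ethenylphenoxy]-2-[4-(benzyloxy)phenyl]ethylidene}-2-(4-methoxyphenyl)-2,3-dihydro-4H-chromen-4-one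
Conditions: 3-mesityl-5,6,7,8-tetrahydro-4H-cyclohepta[d]thiazol-3-ium perchlorate (10 mol %), K2CO3 (20 mol %), THF (0.05 M), 70 °C
Reagents that add atoms: none
Why: The thiazol-2-ylidene adds to the formyl carbon of 15 and proton transfer gives the enaminol (acyl anion equivalent), whose nucleophilic carbon C4 attacks the proximal alkyne carbon C3 while its O–H proton is delivered to C3' in a concerted, Conia-ene-like syn addition, after which loss of the carbene gives ketone 16. The closest known reaction type is the carbene-catalysed intramolecular hydroacylation of unactivated alkynes in 2-(propargyloxy)benzaldehydes to 3-alkylidenechroman-4-ones. Ring C closes in the 6-exo-dig mode, the 7-endo alternative being disfavoured by the short O1–C2 tether. No stereocentre is created; the syn addition fixes the (E) geometry (C4 cis to the new vinylic hydrogen, C2 cis to C2'), and C2 and C2' should be carried through because only substoichiometric carbonate is present. The step needs selection between the two arenes and protection of the product from base-induced isomerization to the 3-alkylflavone: the first is secured by the vinyl mask, which leaves only the unprimed arene able to act as acyl donor, the second by the weak base and by stopping at full conversion.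

**Step 8**
Reactants: 16 (2R,3E)-5,7-bis(benzyloxy)-3-{(2R)-2-[3,5-bis(benzyloxy)-2-ethenylphenoxy]-2-[4-(benzyloxy)phenyl]ethylidene}-2-(4-methoxyphenyl)-2,3-dihydro-4H-chromen-4-one; 17 sodium periodate
Product: 19 2,4-bis(benzyloxy)-6-{(1R,2E)-2-[(2R)-5,7-bis(benzyloxy)-2-(4-methoxyphenyl)-4-oxo-2H-chromen-3(4H)-ylidene]-1-[4-(benzyloxy)phenyl]ethoxy}benzaldehyde, via vicinal diol 18 (not isolated)
Conditions: OsO4 (2 mol %), NaIO4 (3 equiv), 2,6-lutidine (2 equiv), 1,4-dioxane/H2O 3:1, 0 °C to rt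
Reagents that add atoms: sodium periodate (terminal oxygen source, relayed by catalytic OsO4), [Na+].[O-]I(=O)(=O)=O
Why: Lemieux–Johnson cleavage, in which electrophilic OsO4 should dihydroxylate the electron-rich styrene far faster than the electron-poor trisubstituted enone and periodate cleaves the diol to the aldehyde under lutidine buffering, without touching a stereocentre.

**Step 9**
Reactants: 19 2,4-bis(benzyloxy)-6-{(1R,2E)-2-[(2R)-5,7-bis(benzyloxy)-2-(4-methoxyphenyl)-4-oxo-2H-chromen-3(4H)-ylidene]-1-[4-(benzyloxy)phenyl]ethoxy}benzaldehyde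
Product: 20 (2S,3S)-5,7-bis(benzyloxy)-3-{(2R,3S)-5,7-bis(benzyloxy)-2-[4-(benzyloxy)phenyl]-4-oxo-3,4-dihydro-2H-chromen-3-yl}-2-(4-methoxyphenyl)-2,3-dihydro-4H-chromen-4-one
Conditions: 2-(pentafluorophenyl)-6,7-dihydro-5H-pyrrolo[2,1-c][1,2,4]triazol-2-ium tetrafluoroborate (20 mol %), KN(SiMe3)2 (18 mol %), toluene, 0 °C to 23 °C
Reagents that add atoms: none
Why: Intramolecular Stetter reaction, in which the acyl anion equivalent at C4' adds 6-exo-trig to the β-carbon C3' on the face anti to the pseudo-axial 4-methoxyphenyl group at C2, which is also the face that carries the aryloxy tether when H–C2' eclipses the C3=C3' bond to minimise allylic strain (giving the 2',3'-trans relation), and the ring-C enol is then protonated at C3 on the same face by syn transfer, anti to the C2 aryl group (giving the 2,3-cis relation), so that (3S,3'S) should result under substrate control while the slight deficit of base relative to azolium salt guards both new centres against epimerization.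

**Step 10**
Reactants: 20 (2S,3S)-5,7-bis(benzyloxy)-3-{(2R,3S)-5,7-bis(benzyloxy)-2-[4-(benzyloxy)phenyl]-4-oxo-3,4-dihydro-2H-chromen-3-yl}-2-(4-methoxyphenyl)-2,3-dihydro-4H-chromen-4-one
Product: 21 (2S,3S)-3-[(2R,3S)-5,7-dihydroxy-2-(4-hydroxyphenyl)-4-oxo-3,4-dihydro-2H-chromen-3-yl]-5,7-dihydroxy-2-(4-methoxyphenyl)-2,3-dihydro-4H-chromen-4-one
Conditions: H2 (1 atm), 10% Pd/C, EtOAc/MeOH 1:1, rt
Reagents that add atoms: none
Why: Hydrogenolysis removes the five aryl benzyl ethers under neutral conditions that avoid enolization or retro-oxa-Michael epimerization of C2, C3, C3' and C2', while the aryl methyl ether and the more slowly cleaved cyclic benzylic C–O bonds should persist.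

**Compound list**
1 | 2,4,6-trihydroxybenzaldehyde | O=Cc1c(O)cc(O)cc1O | starting material
2 | benzyl bromide | BrCc1ccccc1 | starting material
3 | 2,4-bis(benzyloxy)-6-hydroxybenzaldehyde | O=Cc1c(O)cc(OCc2ccccc2)cc1OCc1ccccc1 | intermediate
4 | 4-(benzyloxy)benzaldehyde | O=Cc1ccc(OCc2ccccc2)cc1 | starting material
5 | ethynylmagnesium bromide | C#C[Mg]Br | starting material
6 | acetic anhydride | CC(=O)OC(C)=O | starting material
7 | bromomagnesium 1-[4-(benzyloxy)phenyl]prop-2-yn-1-olate (racemic, not isolated) | C#CC(O[Mg]Br)c1ccc(OCc2ccccc2)cc1 | intermediate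
8 | rac-1-[4-(benzyloxy)phenyl]prop-2-yn-1-yl acetate | CC(=O)OC(C#C)c1ccc(OCc2ccccc2)cc1 | intermediate
9 | 2,4-bis(benzyloxy)-6-{[(1R)-1-[4-(benzyloxy)phenyl]prop-2-yn-1-yl]oxy}benzaldehyde | C#C[C@@H](Oc1cc(OCc2ccccc2)cc(OCc2ccccc2)c1C=O)c1ccc(OCc2ccccc2)cc1 | intermediate
10 | methyltriphenylphosphonium bromide | C[P+](c1ccccc1)(c1ccccc1)c1ccccc1.[Br-] | starting material
11 | 1,5-bis(benzyloxy)-3-{[(1R)-1-[4-(benzyloxy)phenyl]prop-2-yn-1-yl]oxy}-2-ethenylbenzene | C#C[C@@H](Oc1cc(OCc2ccccc2)cc(OCc2ccccc2)c1C=C)c1ccc(OCc2ccccc2)cc1 | intermediate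
12 | 4-methoxybenzaldehyde | COc1ccc(C=O)cc1 | starting material
13 | methylzinc acetylide of 11 (not isolated) | C[Zn]C#C[C@@H](Oc1cc(OCc2ccccc2)cc(OCc2ccccc2)c1C=C)c1ccc(OCc2ccccc2)cc1 | intermediate
14 | (1S,4S)-4-[3,5-bis(benzyloxy)-2-ethenylphenoxy]-4-[4-(benzyloxy)phenyl]-1-(4-methoxyphenyl)but-2-yn-1-ol | COc1ccc([C@H](O)C#C[C@@H](Oc2cc(OCc3ccccc3)cc(OCc3ccccc3)c2C=C)c2ccc(OCc3ccccc3)cc2)cc1 | intermediate
15 | 2,4-bis(benzyloxy)-6-{[(1R,4S)-4-[3,5-bis(benzyloxy)-2-ethenylphenoxy]-4-[4-(benzyloxy)phenyl]-1-(4-methoxyphenyl)but-2-yn-1-yl]oxy}benzaldehyde | COc1ccc([C@@H](Oc2cc(OCc3ccccc3)cc(OCc3ccccc3)c2C=O)C#C[C@@H](Oc2cc(OCc3ccccc3)cc(OCc3ccccc3)c2C=C)c2ccc(OCc3ccccc3)cc2)cc1 | intermediate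
16 | (2R,3E)-5,7-bis(benzyloxy)-3-{(2R)-2-[3,5-bis(benzyloxy)-2-ethenylphenoxy]-2-[4-(benzyloxy)phenyl]ethylidene}-2-(4-methoxyphenyl)-2,3-dihydro-4H-chromen-4-one | COc1ccc([C@H]2Oc3cc(OCc4ccccc4)cc(OCc4ccccc4)c3C(=O)/C2=C/[C@@H](Oc2cc(OCc3ccccc3)cc(OCc3ccccc3)c2C=C)c2ccc(OCc3ccccc3)cc2)cc1 | intermediate
17 | sodium periodate | [Na+].[O-]I(=O)(=O)=O | starting material
18 | (2R,3E)-5,7-bis(benzyloxy)-3-{(2R)-2-[3,5-bis(benzyloxy)-2-(1,2-dihydroxyethyl)phenoxy]-2-[4-(benzyloxy)phenyl]ethylidene}-2-(4-methoxyphenyl)-2,3-dihydro-4H-chromen-4-one (diol carbon undefined, not isolated) | COc1ccc([C@H]2Oc3cc(OCc4ccccc4)cc(OCc4ccccc4)c3C(=O)/C2=C/[C@@H](Oc2cc(OCc3ccccc3)cc(OCc3ccccc3)c2C(O)CO)c2ccc(OCc3ccccc3)cc2)cc1 | intermediate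
19 | 2,4-bis(benzyloxy)-6-{(1R,2E)-2-[(2R)-5,7-bis(benzyloxy)-2-(4-methoxyphenyl)-4-oxo-2H-chromen-3(4H)-ylidene]-1-[4-(benzyloxy)phenyl]ethoxy}benzaldehyde | COc1ccc([C@H]2Oc3cc(OCc4ccccc4)cc(OCc4ccccc4)c3C(=O)/C2=C/[C@@H](Oc2cc(OCc3ccccc3)cc(OCc3ccccc3)c2C=O)c2ccc(OCc3ccccc3)cc2)cc1 | intermediate
20 | (2S,3S)-5,7-bis(benzyloxy)-3-{(2R,3S)-5,7-bis(benzyloxy)-2-[4-(benzyloxy)phenyl]-4-oxo-3,4-dihydro-2H-chromen-3-yl}-2-(4-methoxyphenyl)-2,3-dihydro-4H-chromen-4-one | COc1ccc([C@H]2Oc3cc(OCc4ccccc4)cc(OCc4ccccc4)c3C(=O)[C@H]2[C@@H]2C(=O)c3c(OCc4ccccc4)cc(OCc4ccccc4)cc3O[C@H]2c2ccc(OCc3ccccc3)cc2)cc1 | intermediate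
21 | (2S,3S)-3-[(2R,3S)-5,7-dihydroxy-2-(4-hydroxyphenyl)-4-oxo-3,4-dihydro-2H-chromen-3-yl]-5,7-dihydroxy-2-(4-methoxyphenyl)-2,3-dihydro-4H-chromen-4-one (2,3-cis; 2',3'-trans) | COc1ccc([C@H]2Oc3cc(O)cc(O)c3C(=O)[C@H]2[C@@H]2C(=O)c3c(O)cc(O)cc3O[C@H]2c2ccc(O)cc2)cc1 | target

**Step count.** Total: 10 steps. Longest linear sequence: 9 steps (4 → 8 → 9 → 11 → 14 → 15 → 16 → 19 → 20 → 21; step 1 supplies phenol 3 on a side branch).

**Steps most likely to fail**

Step 7 (key hydroacylation). The acyl anion equivalent may form too slowly from the hindered, electron-rich 2,6-dioxygenated aldehyde. Propargyl-to-allenyl isomerization may erode C2 and C2'. The exocyclic enone may isomerize under base to the 3-alkylflavone. The fallback sets out from 15 and comes back at 16. A nickel-catalysed reductive cyclization of the ynal (Ni(cod)2, zerovalent nickel, 1,3-dimesitylimidazol-2-ylidene, Et3SiH, THF) forms the same C4–C3 bond by oxidative cyclization of aldehyde and alkyne at nickel and syn hydride delivery to C3'. It should give (2R)-5,7-bis(benzyloxy)-3-{(2R)-2-[3,5-bis(benzyloxy)-2-ethenylphenoxy]-2-[4-(benzyloxy)phenyl]ethylidene}-2-(4-methoxyphenyl)-4-(triethylsilyloxy)chromane F1, a mixture at C4 with the alkene geometry of 16. Bu4NF then liberates the corresponding chroman-4-ol F2, and MnO2 oxidizes this benzylic, allylic carbinol to enone 16 without base.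

Step 9 (Stetter ring closure). Facial selectivity may be poor if the allylic-strain conformer does not dominate. The cis C3 centre (or C3') may epimerize in the basic carbene medium, and the chromanone may open by retro-oxa-Michael reaction. The fallback sets out from 19 and comes back at 20. A reductive ketyl–olefin cyclization with SmI2 (divalent samarium; t-BuOH, THF, −78 °C) joins C4' to C3' without base, and the samarium enolate is protonated at C3 anti to the axial aryl group. It should give (2S,3S)-5,7-bis(benzyloxy)-3-{(2R,3R)-5,7-bis(benzyloxy)-2-[4-(benzyloxy)phenyl]-4-hydroxychroman-3-yl}-2-(4-methoxyphenyl)chroman-4-one F3 as a carbinol mixture. Dess–Martin periodinane then restores the ketone of 20.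

Step 6 (Mitsunobu etherification). The p-methoxybenzylic, propargylic oxyphosphonium ion may ionize, so that substitution loses stereochemical fidelity or gives an allenyl ether by SN2'. The fallback sets out from 11 and comes back at 15, forming the ether at the arene instead of at the carbinol carbon. Alkynylation of 12 as in step 5, but with the antipodal ProPhenol ligand, gives (1R,4S)-4-[3,5-bis(benzyloxy)-2-ethenylphenoxy]-4-[4-(benzyloxy)phenyl]-1-(4-methoxyphenyl)but-2-yn-1-ol F4. Separately, 1,3,5-trifluorobenzene with BnOH/NaH gives 1,3-bis(benzyloxy)-5-fluorobenzene F5, and Vilsmeier–Haack formylation (POCl3, DMF) para to one benzyloxy group gives 2,4-bis(benzyloxy)-6-fluorobenzaldehyde F6. The sodium alkoxide of F4 (NaH, DMF, 0 °C) displaces fluoride from F6 by SNAr ortho to the formyl group. This gives 15 with retention, because the carbinol C–O bond is never broken.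

**Further compounds**
F1 | step 7 | (2R)-5,7-bis(benzyloxy)-3-{(2R)-2-[3,5-bis(benzyloxy)-2-ethenylphenoxy]-2-[4-(benzyloxy)phenyl]ethylidene}-2-(4-methoxyphenyl)-4-(triethylsilyloxy)chromane (C4 undefined) | COc1ccc([C@H]2Oc3cc(OCc4ccccc4)cc(OCc4ccccc4)c3C(O[Si](CC)(CC)CC)/C2=C/[C@@H](Oc2cc(OCc3ccccc3)cc(OCc3ccccc3)c2C=C)c2ccc(OCc3ccccc3)cc2)cc1
F2 | step 7 | (2R)-5,7-bis(benzyloxy)-3-{(2R)-2-[3,5-bis(benzyloxy)-2-ethenylphenoxy]-2-[4-(benzyloxy)phenyl]ethylidene}-2-(4-methoxyphenyl)chroman-4-ol (C4 undefined) | COc1ccc([C@H]2Oc3cc(OCc4ccccc4)cc(OCc4ccccc4)c3C(O)/C2=C/[C@@H](Oc2cc(OCc3ccccc3)cc(OCc3ccccc3)c2C=C)c2ccc(OCc3ccccc3)cc2)cc1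
F3 | step 9 | (2S,3S)-5,7-bis(benzyloxy)-3-{(2R,3R)-5,7-bis(benzyloxy)-2-[4-(benzyloxy)phenyl]-4-hydroxychroman-3-yl}-2-(4-methoxyphenyl)chroman-4-one (C4' undefined) | COc1ccc([C@H]2Oc3cc(OCc4ccccc4)cc(OCc4ccccc4)c3C(=O)[C@H]2[C@@H]2C(O)c3c(OCc4ccccc4)cc(OCc4ccccc4)cc3O[C@H]2c2ccc(OCc3ccccc3)cc2)cc1
F4 | step 6 | (1R,4S)-4-[3,5-bis(benzyloxy)-2-ethenylphenoxy]-4-[4-(benzyloxy)phenyl]-1-(4-methoxyphenyl)but-2-yn-1-ol | COc1ccc([C@@H](O)C#C[C@@H](Oc2cc(OCc3ccccc3)cc(OCc3ccccc3)c2C=C)c2ccc(OCc3ccccc3)cc2)cc1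
F5 | step 6 | 1,3-bis(benzyloxy)-5-fluorobenzene | Fc1cc(OCc2ccccc2)cc(OCc2ccccc2)c1
F6 | step 6 | 2,4-bis(benzyloxy)-6-fluorobenzaldehyde | O=Cc1c(F)cc(OCc2ccccc2)cc1OCc1ccccc1
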